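**Retrosynthetic overview**
1. 23 ⇐ 22 ⇐ 21: acetate and (E)-allylic alcohol come from an (E)-enal, made by cross-metathesis of the 7-endo allyl group of 19 with methacrolein.
2. 19 ⇐ 18 ⇐ 16: the allyl group comes from palladium/formate hydrogenolysis of a 1-acetoxyallyl group; the C2–OMe is placed by silylating O4 first, methylating O2, then losing silicon.
3. 16 ⇐ 12: retro-aldol cleavage of the C3–C10 bond of a hydroxy-adamantane releases the 7-endo aldehyde, which is vinylated.
4. 12 ⇐ 3 + 9 in one flask: enantioselective dearomative C5-alkylation, then acid closes the cyclohexanone ring (C1–C8) and the adamantane ring (C3–C10 aldol) together.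
5. Ring order: phloroglucinol ring of 3 (becomes the C1–C5/C9 ring) → cyclohexanone ring and third (adamantane) ring formed together in step 3 → third ring opened again in step 4.

Numbering used in names: C1 = benzoyl-bearing bridgehead, C2 (OMe/O), C3, C4 (C=O), C5 = prenyl-bearing bridgehead, C6 (CH2), C7, C8 (CMe2), C9 (bridging C=O), C10 = first carbon on C7. "Endo" = on the face of the C2–C4 bridge; prenyl = 3-methylbut-2-enyl. With this numbering the target is (1R,5S,7S), with the C7 side chain endo.

Assumption: the hydrocinchonidinium-derived dimeric catalyst is taken to give the C5 configuration drawn; if it gives the antipode, its hydrocinchoninium pseudo-enantiomer is used. The C10 carbinol centre (drawn in 12 with OH away from the gem-dimethyl group; both epimers in 15–18) is removed in step 6.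

**Step 1**
Reactants: 1 2,4,6-trihydroxybenzophenone; 2 prenyl bromide (2 equiv)
Product: 3 clusiaphenone B
Conditions: 10% aq. KOH, 0 °C
Reagents that add atoms: none
Why: twofold C-alkylation of the phloroglucinol phenoxide in water (C-prenylation at the two free ring carbons), the known preparation of this compound; no stereocentre.

**Step 2**
Reactants: 4 2-bromoacrolein diethyl acetal; 5 acetone
Product: 9 3-acetoxy-3-methyl-2-methylenebutanal, via 2-lithioacrolein acetal 6 (not isolated), via lithium alkoxide 7 (not isolated), via acetate acetal 8 (not isolated)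
Conditions: t-BuLi (2 equiv), THF, −78 °C; acetone; Ac2O, −78 → 0 °C; then 1 M aq. HCl, THF, 0 °C
Reagents that add atoms: acetic anhydride, CC(=O)OC(C)=O; water, O
Why: bromine–lithium exchange gives the α-acrolein anion equivalent, which adds 1,2 to acetone; the tertiary lithium alkoxide is O-acylated in situ, and the unsaturated diethyl acetal is hydrolysed in the acidic work-up (no stereocentre).

**Step 3**
Reactants: 3 clusiaphenone B; 9 3-acetoxy-3-methyl-2-methylenebutanal
Product: 12 hydroxy-adamantane trione, via dearomatized enal 10 (not isolated), via 7-endo aldehyde 11 (not isolated)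
Conditions: 2,7-bis[O(9)-allylhydrocinchonidinium-N-methyl]naphthalene dibromide (25 mol %), CsOH·H2O, 4 Å MS, CH2Cl2, −60 °C; then conc. HCl, THF, −60 °C → rt
Reagents that add atoms: none
Why: Proposed new method: within the chiral ammonium ion pair a prenyl-bearing ring carbon of 3 adds to the enal and acetate is lost (Michael addition/E1cB, enantioselective alkylative dearomatization, sets C5), and acidifying the cold mixture before any base-mediated second Michael closure lets the benzoyl-bearing enol carbon C1 add to the protonated β,β-dimethyl enal (acid-mediated intramolecular Michael addition, C1–C8, C1 fixed by the bridge), after which the enolized diketone carbon C3 adds to the aldehyde (intramolecular aldol, geometrically possible only from the 7-endo epimer, so the reversible aldol selects C7); the closest known reactions are the phase-transfer-catalysed enantioselective alkylative dearomatization–annulation of clusiaphenone B with an α-acetoxy enal (recalled as this same enal) and the HCl-mediated cyclization of the racemic mono-adduct to this hydroxy-adamantane.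

**Step 4**
Reactants: 12 hydroxy-adamantane trione; 13 vinylmagnesium bromide
Product: 16 7-endo-(1-acetoxyallyl) diketone, via aldehyde enolate 14 (not isolated), via vinyl adduct bis-alkoxide 15 (not isolated)
Conditions: CH2=CHMgBr (6 equiv), CeCl3, THF, −78 → −20 °C; Ac2O, −78 → 0 °C; sat. aq. NaHCO3/MeOH work-up
Reagents that add atoms: acetic anhydride, CC(=O)OC(C)=O
Why: deprotonation triggers retro-aldol fragmentation to the stabilized 1,3-diketonate and the 7-endo aldehyde, which the weakly basic organocerium reagent captures by 1,2-addition before C7 can epimerize (retro-aldol/vinylcerium addition, known on this core); the far more basic secondary alkoxide is then O-acetylated, any enol acetate being cleaved in the work-up, and C10 forms as an inconsequential epimer mixture.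

**Step 5**
Reactants: 16 7-endo-(1-acetoxyallyl) diketone
Product: 18 C2 methyl enol ether acetate, via 4-O-silyl enol ether 17 (not isolated)
Conditions: TIPSOTf (1.1 equiv), 2,6-di-tert-butyl-4-methylpyridine, CH2Cl2, −78 °C; MeOTf (3 equiv), −78 → 0 °C; MeOH/Et3N, then aq. NaHCO3
Reagents that add atoms: methyl trifluoromethanesulfonate, COS(=O)(=O)C(F)(F)F
Why: Proposed new method: the bulky silyl triflate silylates the diketone enol at the less hindered O4 (next to the C5 prenyl CH2, not the benzoyl/gem-dimethyl side), methyl triflate then alkylates the carbonyl oxygen O2 of the vinylogous silyl ester to a 1,3-dioxyallyl cation, and triflate removes silicon from O4, leaving the methyl enol ether at C2; the closest known reactions are O-alkylation of vinylogous esters by Meerwein-type reagents to 1,3-dialkoxyallyl cations and regioselective O-silylation of cyclic 1,3-diketones.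

**Step 6**
Reactants: 18 C2 methyl enol ether acetate
Product: 19 7-endo-allyl methyl enol ether
Conditions: Pd2(dba)3 (5 mol %), PBu3, HCO2H, Et3N, THF, 40 °C
Reagents that add atoms: none
Why: Tsuji-type hydrogenolysis: zerovalent palladium ionizes the allylic acetate and the formate-derived hydride is delivered to the more substituted allyl terminus, giving the terminal alkene and erasing C10 (known on the 7-epi-nemorosone series); the protected diketone cannot attack the allyl complex.

**Step 7**
Reactants: 19 7-endo-allyl methyl enol ether; 20 methacrolein (10 equiv)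
Product: 21 (E)-enal
Conditions: second-generation Hoveyda–Grubbs catalyst RuCl2(H2IMes)(=CH-C6H4-2-OiPr) (10 mol %), CH2Cl2, 40 °C
Reagents that add atoms: none
Why: olefin cross-metathesis of the only monosubstituted alkene with an electron-poor 1,1-disubstituted partner, which gives the 2-methyl-2-enal with high E selectivity under thermodynamic control; the trisubstituted prenyl alkenes do not compete.

**Step 8**
Reactants: 21 (E)-enal
Product: 22 (E)-allylic alcohol
Conditions: NaBH4, CeCl3·7H2O, MeOH/THF, −78 °C
Reagents that add atoms: none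
Why: Luche 1,2-reduction of the unhindered conjugated aldehyde; the C9 and benzoyl ketones sit between quaternary carbons and the C4 carbonyl is a vinylogous ester, so they are not reduced at this temperature, and the alkene geometry is untouched.

**Step 9**
Reactants: 22 (E)-allylic alcohol
Product: 23 target
Conditions: Ac2O, pyridine, DMAP (cat.), CH2Cl2, 0 °C
Reagents that add atoms: acetic anhydride, CC(=O)OC(C)=O
Why: DMAP-catalysed O-acetylation of the primary allylic alcohol (nucleophilic acyl transfer); no stereocentre or alkene geometry is affected.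

**Compound list**
1 | 2,4,6-trihydroxybenzophenone | O=C(c1ccccc1)c1c(O)cc(O)cc1O | starting material
2 | prenyl bromide (1-bromo-3-methylbut-2-ene) | CC(C)=CCBr | starting material
3 | clusiaphenone B, 2,4,6-trihydroxy-3,5-diprenylbenzophenone | O=C(c1ccccc1)c1c(O)c(CC=C(C)C)c(O)c(CC=C(C)C)c1O | intermediate
4 | 2-bromoacrolein diethyl acetal (2-bromo-3,3-diethoxyprop-1-ene) | C=C(Br)C(OCC)OCC | starting material
5 | acetone | CC(C)=O | starting material
6 | 2-lithio-3,3-diethoxyprop-1-ene | C=C([Li])C(OCC)OCC | intermediate
7 | lithium 3-(diethoxymethyl)-2-methylbut-3-en-2-olate | C=C(C(OCC)OCC)C(C)(C)O[Li] | intermediate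
8 | 3-(diethoxymethyl)-2-methylbut-3-en-2-yl acetate | C=C(C(OCC)OCC)C(C)(C)OC(C)=O | intermediate
9 | 3-acetoxy-3-methyl-2-methylenebutanal | C=C(C=O)C(C)(C)OC(C)=O | intermediate
10 | 2-benzoyl-3,5-dihydroxy-4,6-diprenyl-6-(2-formyl-3-methylbut-2-enyl)cyclohexa-2,4-dien-1-one (one tautomer; quaternary carbon configured as C5 of 23) | CC(C)=CC[C@]1(CC(C=O)=C(C)C)C(O)=C(CC=C(C)C)C(O)=C(C(=O)c2ccccc2)C1=O | intermediate
11 | 1-benzoyl-7-endo-formyl-2-hydroxy-8,8-dimethyl-3,5-diprenylbicyclo[3.3.1]non-2-ene-4,9-dione (C1, C5, C7 as in 23) | OC1=C(CC=C(C)C)C(=O)[C@]2(CC=C(C)C)C[C@H](C=O)C(C)(C)[C@@]1(C(=O)c1ccccc1)C2=O | intermediate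
12 | hydroxy-adamantane trione: the bicyclic 2,4,9-trione of 11 with C3 and C7 bridged by CH(OH) (C10); C1, C5, C7 as in 23, OH on the side away from the gem-dimethyl group | O=C1[C@@]4(CC=C(C)C)C(=O)[C@]2(CC=C(C)C)C[C@H]([C@@H]4O)C(C)(C)[C@@]1(C(=O)c1ccccc1)C2=O | intermediate
13 | vinylmagnesium bromide | C=C[Mg]Br | starting material
14 | bromomagnesium enolate of 11 (ring-opened 7-endo aldehyde; written as the magnesium salt) | Br[Mg]OC1=C(CC=C(C)C)C(=O)[C@]2(CC=C(C)C)C[C@H](C=O)C(C)(C)[C@@]1(C(=O)c1ccccc1)C2=O | intermediate
15 | bis(bromomagnesium) salt of the 7-endo-(1-hydroxyallyl) diketone (both C10 epimers) | Br[Mg]OC1=C(CC=C(C)C)C(=O)[C@]2(CC=C(C)C)C[C@H](C(O[Mg]Br)C=C)C(C)(C)[C@@]1(C(=O)c1ccccc1)C2=O | intermediate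
16 | 7-endo-(1-acetoxyprop-2-enyl)-1-benzoyl-2-hydroxy-8,8-dimethyl-3,5-diprenylbicyclo[3.3.1]non-2-ene-4,9-dione (enol tautomer drawn; both C10 epimers) | OC1=C(CC=C(C)C)C(=O)[C@]2(CC=C(C)C)C[C@H](C(OC(C)=O)C=C)C(C)(C)[C@@]1(C(=O)c1ccccc1)C2=O | intermediate
17 | 4-O-triisopropylsilyl enol ether of 16 (C2 ketone, C3=C4–OSi) | O=C1C(CC=C(C)C)=C(O[Si](C(C)C)(C(C)C)C(C)C)[C@]2(CC=C(C)C)C[C@H](C(OC(C)=O)C=C)C(C)(C)[C@@]1(C(=O)c1ccccc1)C2=O | intermediate
18 | 7-endo-(1-acetoxyprop-2-enyl)-1-benzoyl-2-methoxy-8,8-dimethyl-3,5-diprenylbicyclo[3.3.1]non-2-ene-4,9-dione | COC1=C(CC=C(C)C)C(=O)[C@]2(CC=C(C)C)C[C@H](C(OC(C)=O)C=C)C(C)(C)[C@@]1(C(=O)c1ccccc1)C2=O | intermediate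
19 | 7-endo-allyl-1-benzoyl-2-methoxy-8,8-dimethyl-3,5-diprenylbicyclo[3.3.1]non-2-ene-4,9-dione | COC1=C(CC=C(C)C)C(=O)[C@]2(CC=C(C)C)C[C@H](CC=C)C(C)(C)[C@@]1(C(=O)c1ccccc1)C2=O | intermediate
20 | methacrolein | C=C(C)C=O | starting material
21 | 7-endo-[(E)-3-methyl-4-oxobut-2-enyl] analogue of 19 | COC1=C(CC=C(C)C)C(=O)[C@]2(CC=C(C)C)C[C@H](C/C=C(\C)C=O)C(C)(C)[C@@]1(C(=O)c1ccccc1)C2=O | intermediate
22 | 7-endo-[(E)-4-hydroxy-3-methylbut-2-enyl] analogue of 19 | COC1=C(CC=C(C)C)C(=O)[C@]2(CC=C(C)C)C[C@H](C/C=C(\C)CO)C(C)(C)[C@@]1(C(=O)c1ccccc1)C2=O | intermediate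
23 | (1R,5S,7S)-7-endo-[(E)-4-acetoxy-3-methylbut-2-enyl]-1-benzoyl-2-methoxy-8,8-dimethyl-3,5-diprenylbicyclo[3.3.1]non-2-ene-4,9-dione | COC1=C(CC=C(C)C)C(=O)[C@]2(CC=C(C)C)C[C@H](C/C=C(\C)COC(C)=O)C(C)(C)[C@@]1(C(=O)c1ccccc1)C2=O | target

**Step count and risks**
Total step count: 9. Longest linear sequence: 8 steps (1 → 3 → 12 → 16 → 18 → 19 → 21 → 22 → 23; the branch from 4 through 9 is equally long).

Steps most likely to fail:

Step 3. Under the basic phase-transfer conditions the mono-adduct can close by a second Michael addition at the other prenyl-bearing carbon (the regioisomeric adamantane) before the acid quench, and the level and sense of enantioselection are uncertain. Fallback, setting out from 3 and 9 and returning at 12: alkylate with LiHMDS in THF (−78 → 0 °C), where the lithium enolate stops at the mono-adduct, and isolate the racemic dearomatized enal F1. Treat it with conc. HCl/THF to obtain the hydroxy-adamantane as a racemate, that is 12 together with its mirror-image adamantanol F2. Resolve by preparative chromatography on a chiral stationary phase and carry 12 on.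

Step 5. Silylation may not be fully O4-selective, or the methylation of the hindered O2 may be slow. Fallback, setting out from 16 and returning at 18: methylate the enol directly with TMSCHN2 in MeOH/toluene, which gives 18 together with the 4-O-methyl regioisomer F3. Separate the two by chromatography. Demethylate F3 with LiI/2,6-lutidine back to 16 and recycle it.

Step 7. Metathesis with methacrolein can stall (oligomerization of the aldehyde, catalyst decay), and the following reduction must spare three other carbonyl groups. Fallback, setting out from 19 and returning at 23: one cross-metathesis with a large excess of 2-methylallyl acetate and the same ruthenium catalyst forms the allylic acetate directly and bypasses steps 8 and 9. The price is lower E-selectivity; the (Z)-isomer F4 is removed on AgNO3-impregnated silica.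

**Further compounds**
F1 | step 3 | racemic 2-benzoyl-3,5-dihydroxy-4,6-diprenyl-6-(2-formyl-3-methylbut-2-enyl)cyclohexa-2,4-dien-1-one (racemic 10) | O=CC(=C(C)C)CC1(CC=C(C)C)C(O)=C(CC=C(C)C)C(O)=C(C(=O)c2ccccc2)C1=O
F2 | step 3 | mirror image of hydroxy-adamantane 12 (second component of the racemate) | O=C1[C@]4(CC=C(C)C)C(=O)[C@@]2(CC=C(C)C)C[C@@H]([C@H]4O)C(C)(C)[C@]1(C(=O)c1ccccc1)C2=O
F3 | step 5 | 4-O-methyl regioisomer of 18 (C2 ketone, C3=C4–OMe) | O=C1C(CC=C(C)C)=C(OC)[C@]2(CC=C(C)C)C[C@H](C(OC(C)=O)C=C)C(C)(C)[C@@]1(C(=O)c1ccccc1)C2=O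
F4 | step 7 | (Z)-isomer of 23 in the C7 side chain | COC1=C(CC=C(C)C)C(=O)[C@]2(CC=C(C)C)C[C@H](C/C=C(/C)COC(C)=O)C(C)(C)[C@@]1(C(=O)c1ccccc1)C2=O
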